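A direct plan would hydroborate eugenol A1 to dihydroconiferyl alcohol A2, dearomatise A2 with PhI(OAc)2 to the spiro dienone ether A3, and let the oxygen of 4-propylsyringol A4 open A3 in an acid-catalysed SN2′ step, so that the ether bond would be made to a carbon of the hydroxylated ring. Its weakest steps would be:
- the ring-opening aryloxylation, because a hindered 2,6-dimethoxyphenol would have to act as an O-nucleophile at a dienone carbon in a reaction type without precedent, while electron transfer from the easily oxidised syringol and acid-induced rearomatisation of A3 would compete;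
- the oxidative spirocyclisation, because an ortho-methoxyphenol could also be attacked at its methoxylated carbon and the spiro ether would be acid-labile;
- the hydroboration, which would spend a second equivalent of 9-BBN on the free phenol.

Ring A (2,6-dimethoxy-4-propylphenoxy) is treated as a latent, symmetrical 5-propylcyclohexane-1,3-dione: its C1 lies between the methoxylated C2 and C6, and the propyl group sits on C4. The ring is built from hept-3-en-2-one and malonate, and the ether bond O–C1 is cut: a rhodium carbenoid at C2 of the dione inserts into the O–H bond of a ring B phenol (a 4-O-benzyl 5-hydroxyferulate), and oxidative aromatisation with methylation then reveals ring A. The hindered C–O bond thus forms at a carbenoid carbon with ring B as the nucleophile, so that no dearomatisation of ring B, no unprecedented aryloxylation and no hydroboration appear.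

Key step: step 5

Assumption: (E)-hept-3-en-2-one, dimethyl malonate, 5-hydroxyvanillin (3,4-dihydroxy-5-methoxybenzaldehyde) and methyl (triphenylphosphoranylidene)acetate are taken as commercial starting materials.

Step 1
Reactants: 1 (E)-hept-3-en-2-one; 2 dimethyl malonate
Product: 6 5-propylcyclohexane-1,3-dione, via Michael adduct 3 (not isolated), via cyclic keto ester 4 (not isolated), via keto acid 5 (not isolated)
Conditions: NaOMe (1.1 equiv), MeOH, reflux; then 2 M NaOH, reflux; then HCl to pH 1, reflux
Reagents that add atoms: none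
Why: Michael addition of the malonate anion to the enone β-carbon gives 3, whose methyl ketone enolate closes the six-membered ring on one ester (intramolecular Claisen condensation of the dimedone type) to 4, and saponification to 5 followed by decarboxylation should give the achiral dione 6, so that ring A is built from open-chain precursors with the propyl group already opposite the future ether carbon; the transient stereocentres of 3 to 5 vanish in 6.

Step 2
Reactants: 6 5-propylcyclohexane-1,3-dione
Product: 7 2-diazo-5-propylcyclohexane-1,3-dione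
Conditions: 4-acetamidobenzenesulfonyl azide (1.1 equiv), Et3N, MeCN, 0 °C → rt
Reagents that add atoms: 4-acetamidobenzenesulfonyl azide, CC(=O)Nc1ccc(cc1)S(=O)(=O)N=[N+]=[N-]
Why: Regitz diazo transfer to the doubly activated C2 methylene of a 1,3-dione is a standard reaction and forms no stereocentre.

Step 3
Reactants: 8 5-hydroxyvanillin (3,4-dihydroxy-5-methoxybenzaldehyde)
Product: 9 4-(benzyloxy)-3-hydroxy-5-methoxybenzaldehyde
Conditions: BnBr (1.05 equiv), Li2CO3 (1.1 equiv), DMF, 45 °C
Reagents that add atoms: benzyl bromide, BrCc1ccccc1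
Why: Williamson etherification under weak base: the hydroxyl para to the formyl group is the more acidic one, so only its phenoxide should form and be benzylated, which leaves the 3-hydroxyl free for step 5.

Step 4
Reactants: 9 4-(benzyloxy)-3-hydroxy-5-methoxybenzaldehyde; 10 methyl (triphenylphosphoranylidene)acetate
Product: 11 methyl (E)-3-[4-(benzyloxy)-3-hydroxy-5-methoxyphenyl]prop-2-enoate
Conditions: toluene, 90 °C
Reagents that add atoms: none
Why: Wittig olefination with a stabilised ylide tolerates the free phenol and should give the E cinnamate, whose geometry is without consequence because the double bond is hydrogenated in step 7.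

Step 5
Reactants: 7 2-diazo-5-propylcyclohexane-1,3-dione; 11 methyl (E)-3-[4-(benzyloxy)-3-hydroxy-5-methoxyphenyl]prop-2-enoate
Product: 13 methyl (E)-3-{4-(benzyloxy)-3-[(2,6-dioxo-4-propylcyclohexyl)oxy]-5-methoxyphenyl}prop-2-enoate, via rhodium carbenoid 12 (not isolated)
Conditions: Rh2(OAc)4 (2 mol%), PhF, 80 °C, 7 (1.2 equiv) added over 2 h
Reagents that add atoms: none
Why: Dirhodium tetraacetate should decompose 7 with loss of N2 to the electrophilic carbenoid 12, flanked by two carbonyl groups; the phenolic oxygen of 11 adds to the carbenoid carbon and proton transfer from oxygen to the dione enolate releases the catalyst and gives 13 (rhodium carbene O–H insertion). The closest known reaction type is the dirhodium-catalysed O–H insertion of 2-diazo-1,3-dicarbonyl compounds into alcohols and phenols. No ring is closed, and the new sp3 centre at C2 of the dione needs no control, since it is flattened in the enol form of 13 and becomes aromatic C1 of ring A in step 6. The step needs O–H insertion to win over Wolff ring contraction and over attack of the carbenoid on the arene C–H bonds, the benzyl ether oxygen and the alkene. This is secured by the single acidic O–H of 11, which traps the carbenoid irreversibly through proton transfer, by the electron-poor acrylate-conjugated alkene, and by the slow addition of 7. The hindered C–O bond of the tetra-ortho-oxygenated diaryl ether is thereby formed before ring A is aromatic, so that no di-ortho-substituted aryl partner has to undergo C(sp2)–O coupling.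

Step 6
Reactants: 13 methyl (E)-3-{4-(benzyloxy)-3-[(2,6-dioxo-4-propylcyclohexyl)oxy]-5-methoxyphenyl}prop-2-enoate
Product: 16 methyl (E)-3-[4-(benzyloxy)-3-(2,6-dimethoxy-4-propylphenoxy)-5-methoxyphenyl]prop-2-enoate, via vinylogous ester 14 (not isolated), via monomethyl ether 15 (not isolated)
Conditions: I2 (2.2 equiv), MeOH, reflux; evaporate; then Me2SO4, K2CO3, acetone, reflux
Reagents that add atoms: methanol, CO; dimethyl sulfate, COS(=O)(=O)OC
Why: Iodine–methanol oxidative aromatisation of a 2-substituted cyclohexane-1,3-dione: acid-catalysed formation of vinylogous ester 14, iodination of its dienol ether and loss of HI should give, after tautomerisation, phenol 15 (in part already 16), and the telescoped Williamson methylation should converge all material on 16, while the acrylate-conjugated ring B is deactivated toward iodination and Friedel–Crafts cyclisation; the stereo-elements of 13 are erased.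

Step 7
Reactants: 16 methyl (E)-3-[4-(benzyloxy)-3-(2,6-dimethoxy-4-propylphenoxy)-5-methoxyphenyl]prop-2-enoate
Product: 17 methyl 3-[3-(2,6-dimethoxy-4-propylphenoxy)-4-hydroxy-5-methoxyphenyl]propanoate
Conditions: H2 (1 atm), 10% Pd/C, EtOAc–MeOH, rt
Reagents that add atoms: none
Why: Heterogeneous catalytic hydrogenation should saturate the cinnamate double bond and hydrogenolyse the benzyl ether in one operation, while the diaryl ether, the methyl ethers and the ester are inert.

Step 8
Reactants: 17 methyl 3-[3-(2,6-dimethoxy-4-propylphenoxy)-4-hydroxy-5-methoxyphenyl]propanoate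
Product: 18 2-(2,6-dimethoxy-4-propylphenoxy)-4-(3-hydroxypropyl)-6-methoxyphenol (target)
Conditions: LiAlH4 (3 equiv), THF, 0 °C → rt; dilute HCl work-up
Reagents that add atoms: none
Why: Hydride reduction of the methyl ester to the primary alcohol, with the phenol merely deprotonated and recovered on work-up; the target is achiral, so no stereocentre has to be set.

**Compound list**

1 | (E)-hept-3-en-2-one | CCC/C=C/C(C)=O | starting material
2 | dimethyl malonate | COC(=O)CC(=O)OC | starting material
3 | dimethyl 2-(2-oxoheptan-4-yl)propanedioate (racemic) | CCCC(CC(C)=O)C(C(=O)OC)C(=O)OC | intermediate (not isolated)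
4 | methyl 2,4-dioxo-6-propylcyclohexane-1-carboxylate (racemic, present as its sodium enolate) | CCCC1CC(=O)CC(=O)C1C(=O)OC | intermediate (not isolated)
5 | 2,4-dioxo-6-propylcyclohexane-1-carboxylic acid (racemic) | CCCC1CC(=O)CC(=O)C1C(O)=O | intermediate (not isolated)
6 | 5-propylcyclohexane-1,3-dione (achiral) | CCCC1CC(=O)CC(=O)C1 | intermediate
7 | 2-diazo-5-propylcyclohexane-1,3-dione (achiral) | CCCC1CC(=O)C(=[N+]=[N-])C(=O)C1 | intermediate
8 | 5-hydroxyvanillin, 3,4-dihydroxy-5-methoxybenzaldehyde | COc1cc(C=O)cc(O)c1O | starting material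
9 | 4-(benzyloxy)-3-hydroxy-5-methoxybenzaldehyde | COc1cc(C=O)cc(O)c1OCc1ccccc1 | intermediate
10 | methyl (triphenylphosphoranylidene)acetate | COC(=O)C=P(c1ccccc1)(c1ccccc1)c1ccccc1 | starting material
11 | methyl (E)-3-[4-(benzyloxy)-3-hydroxy-5-methoxyphenyl]prop-2-enoate | COC(=O)/C=C/c1cc(O)c(OCc2ccccc2)c(OC)c1 | intermediate
12 | Rh2(OAc)4-bound carbene at C2 of 5-propylcyclohexane-1,3-dione (the dirhodium tetraacetate unit is drawn as one Rh atom) | CCCC1CC(=O)C(=[Rh])C(=O)C1 | intermediate (not isolated)
13 | methyl (E)-3-{4-(benzyloxy)-3-[(2,6-dioxo-4-propylcyclohexyl)oxy]-5-methoxyphenyl}prop-2-enoate (drawn as the diketone, expected mainly as its enol; cis/trans relation of ring substituents undefined and lost in step 6) | CCCC1CC(=O)C(Oc2cc(/C=C/C(=O)OC)cc(OC)c2OCc2ccccc2)C(=O)C1 | intermediate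
14 | methyl (E)-3-{4-(benzyloxy)-3-methoxy-5-[(2-methoxy-6-oxo-4-propylcyclohex-1-en-1-yl)oxy]phenyl}prop-2-enoate (racemic) | CCCC1CC(OC)=C(Oc2cc(/C=C/C(=O)OC)cc(OC)c2OCc2ccccc2)C(=O)C1 | intermediate (not isolated)
15 | methyl (E)-3-[4-(benzyloxy)-3-(2-hydroxy-6-methoxy-4-propylphenoxy)-5-methoxyphenyl]prop-2-enoate | CCCc1cc(O)c(Oc2cc(/C=C/C(=O)OC)cc(OC)c2OCc2ccccc2)c(OC)c1 | intermediate (not isolated)
16 | methyl (E)-3-[4-(benzyloxy)-3-(2,6-dimethoxy-4-propylphenoxy)-5-methoxyphenyl]prop-2-enoate | CCCc1cc(OC)c(Oc2cc(/C=C/C(=O)OC)cc(OC)c2OCc2ccccc2)c(OC)c1 | intermediate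
17 | methyl 3-[3-(2,6-dimethoxy-4-propylphenoxy)-4-hydroxy-5-methoxyphenyl]propanoate | CCCc1cc(OC)c(Oc2cc(CCC(=O)OC)cc(OC)c2O)c(OC)c1 | intermediate
18 | 2-(2,6-dimethoxy-4-propylphenoxy)-4-(3-hydroxypropyl)-6-methoxyphenol (achiral) | CCCc1cc(OC)c(Oc2cc(CCCO)cc(OC)c2O)c(OC)c1 | target

Total step count: 8. Longest linear sequence: 6 steps (steps 1, 2, 5, 6, 7, 8 or steps 3, 4, 5, 6, 7, 8).

**Steps most likely to fail**

Step 5 (carbene O–H insertion). The carbenoid may undergo Wolff ring contraction, may attack the electron-rich arene, or a second carbenoid may capture the acidic enol of the product. The fallback is a copper-mediated Ullmann ether synthesis that sets out from 6 and 11 and returns at 16. Dione 6 alone would be aromatised with I2 in MeOH and methylated (Me2SO4, K2CO3) to 1,3-dimethoxy-5-propylbenzene F1. F1 would be lithiated between the two methoxy groups (n-BuLi, THF, 0 °C) and quenched with I2 to 2-iodo-1,3-dimethoxy-5-propylbenzene F2. F2 would then be coupled with phenol 11 (CuI, picolinic acid, K3PO4, DMSO, 90 °C) to give 16 directly.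

Step 6 (aromatisation). The HI that is set free may cleave the benzyl ether, iodine may substitute ring B, or the dione may condense onto ring B with loss of water to a furan. The fallback works under basic, non-oxidising enolate chemistry, sets out from 13 and returns at 16. O-Methylation with Me3SiCHN2 (MeOH–toluene, rt) would give 14, isolated here. Kinetic deprotonation at the α′-methylene (LiN(SiMe3)2, THF, −78 °C) and trapping with PhSeCl would give methyl (E)-3-{4-(benzyloxy)-3-methoxy-5-[(2-methoxy-6-oxo-5-(phenylselanyl)-4-propylcyclohex-1-en-1-yl)oxy]phenyl}prop-2-enoate F3. Oxidation with H2O2 and pyridine, selenoxide syn-elimination and tautomerisation would give 15, and Me2SO4 with K2CO3 would give 16.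

Step 3 (mono-benzylation). Alkylation of both hydroxyls or of the wrong one may erode the regiochemistry on which the ether position depends. The fallback fixes the free hydroxyl by its position: it replaces 8 by commercial 5-bromovanillin F4, takes up 10 and returns at 11. Benzylation of the single hydroxyl (BnBr, K2CO3, DMF) would give 4-(benzyloxy)-3-bromo-5-methoxybenzaldehyde F5. Wittig reaction with 10 would give methyl (E)-3-[4-(benzyloxy)-3-bromo-5-methoxyphenyl]prop-2-enoate F6. Miyaura borylation (bis(pinacolato)diboron, Pd(dppf)Cl2, KOAc, dioxane, 90 °C) would give methyl (E)-3-[4-(benzyloxy)-3-methoxy-5-(4,4,5,5-tetramethyl-1,3,2-dioxaborolan-2-yl)phenyl]prop-2-enoate F7. Oxidation (NaBO3·4H2O, THF–H2O, rt) would give 11.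

**Further compounds**

F1 | step 5 | 1,3-dimethoxy-5-propylbenzene | CCCc1cc(OC)cc(OC)c1
F2 | step 5 | 2-iodo-1,3-dimethoxy-5-propylbenzene | CCCc1cc(OC)c(I)c(OC)c1
F3 | step 6 | methyl (E)-3-{4-(benzyloxy)-3-methoxy-5-[(2-methoxy-6-oxo-5-(phenylselanyl)-4-propylcyclohex-1-en-1-yl)oxy]phenyl}prop-2-enoate (mixture of diastereomers) | CCCC1CC(OC)=C(Oc2cc(/C=C/C(=O)OC)cc(OC)c2OCc2ccccc2)C(=O)C1[Se]c1ccccc1
F4 | step 3 | 5-bromovanillin (3-bromo-4-hydroxy-5-methoxybenzaldehyde) | COc1cc(C=O)cc(Br)c1O
F5 | step 3 | 4-(benzyloxy)-3-bromo-5-methoxybenzaldehyde | COc1cc(C=O)cc(Br)c1OCc1ccccc1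
F6 | step 3 | methyl (E)-3-[4-(benzyloxy)-3-bromo-5-methoxyphenyl]prop-2-enoate | COC(=O)/C=C/c1cc(Br)c(OCc2ccccc2)c(OC)c1
F7 | step 3 | methyl (E)-3-[4-(benzyloxy)-3-methoxy-5-(4,4,5,5-tetramethyl-1,3,2-dioxaborolan-2-yl)phenyl]prop-2-enoate | COC(=O)/C=C/c1cc(B2OC(C)(C)C(C)(C)O2)c(OCc2ccccc2)c(OC)c1
A1 | direct plan | eugenol (4-allyl-2-methoxyphenol) | C=CCc1ccc(O)c(OC)c1
A2 | direct plan | dihydroconiferyl alcohol, 4-(3-hydroxypropyl)-2-methoxyphenol | COc1cc(CCCO)ccc1O
A3 | direct plan | (±)-7-methoxy-1-oxaspiro[4.5]deca-6,9-dien-8-one | COC1=CC2(CCCO2)C=CC1=O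
A4 | direct plan | 4-propylsyringol (2,6-dimethoxy-4-propylphenol) | CCCc1cc(OC)c(O)c(OC)c1
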